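The readings were computed with made-up constants, noise included.

The reading at 30 h compares flasks that start with none of their solid substrate in solution.

| setting | Wednesday's | delta | alpha | zeta | beta | eta | gamma |
|---|---|---|---|---|---|---|---|
| solid substrate | 0.055 M | 0.050 M | 0.015 M | 0.15 M | 0.10 M | 0.015 M | 0.015 M |
| catalyst | 9.6 mol% | 9.6 mol% | 3 mol% | 30 mol% | 9.6 mol% | 9.6 mol% | 6 mol% |
| remark | run made earlier |  |  |  |  |  |  |
| time |  | 30 h | 30 h | 30 h | 30 h | 30 h | 30 h |

Wednesday's run (percent of the solid substrate charged)

| time / h | target / % | side product / % |
|---|---|---|
| 0.500 | 0.2 | 0.9 |
| 0.667 | 1.1 | 0 |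
| 1.00 | 1.5 | 1.1 |
| 1.50 | 2.5 | 2.6 |
| 2.50 | 4.4 | 2.9 |
| 4.00 | 7.1 | 7.3 |
| 6.00 | 11.1 | 8.9 |

(readings scatter by 0.5 percentage points)

* the flasks by share of target in all that became target or side product or isomer of the product, highest first, at 30 h (delta / alpha / zeta / beta / eta / gamma)
* the same order at 6.0 h (delta / alpha / zeta / beta / eta / gamma)
* the share of target in all that became target or side product or isomer of the product of the flask you put first, at 30 h
* the share of target in all that became target or side product or isomer of the product of the flask you put last, at 30 h

- solid substrate is a solid; its amount is given per volume of the solution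
- the numbers in the tables scatter with a standard deviation of 0.5 percentage points
- at the start none of the solid substrate is in solution
- what has only dissolved of solid substrate counts as not reacted
- no earlier run changes the charge of catalyst; that part of a forecast is a guess

Wednesday's target and side product climb nearly straight, so their curve can be replaced by its mean. At 6.00 h the two readings together give 1.83 mM h⁻¹: the feed rate F, the solid substrate per litre and hour that ends as either product, a zero-order supply. The mean to 4.00 h gives 1.98 mM h⁻¹, so this replacement carries an error of about 8.00%.

Taking F as equal in every flask while solid stands is a guess, since no earlier run changes the catalyst. A charge then lasts c(solid substrate)/F: 8.20 h at 0.015 M, 27.3 h in delta, 54.5 h in beta and 81.8 h in zeta. Beta and zeta should therefore still be fed at 30 h, with beta reckoned at 55.0% conversion. F gives no split between the products, so this reckoning names no share.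

The forecast gives zeta > beta > delta > eta > gamma > alpha at 30 h and zeta > beta > delta > eta > gamma > alpha at 6.0 h, with 75% for its first flask and 10% for its last at 30 h, on the guess that “selectivity follows absolute catalyst concentration”.

The flasks give beta > zeta > delta > eta > gamma > alpha at 30 h and zeta > beta > delta > eta > gamma > alpha at 6.0 h, with 57.5% in beta and 9.08% in alpha. Beta's conversion is 59.1%, against the reckoned 55.0%.

    starting material + catalyst → catalyst + target (k = 262 L mol⁻¹ h⁻¹)
    starting material → side product (k = 1.16 h⁻¹)
    target + catalyst ⇌ isomer of the product + catalyst, rate k3*[catalyst]*[target] forward; the back reaction follows from the equilibrium constant (K = 1.30, k = 1.39 L mol⁻¹ h⁻¹)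
    solid substrate ⇌ starting material, rate k4*(cs4 - [starting material]) while solid is left; crystals form when [starting material] > cs4 (solubility = 47.0 mM, k = 0.0428 h⁻¹)

Beta has not come to rest at 30.0 h: 41% of its solid substrate remains, solid or dissolved, and target is made 3.51 times as fast as it is used up, each step taken net. At 300 h beta holds 0% solid substrate, and its share has fallen from 57.5% to 29.8%. Over that stretch target goes from 34.0% to 29.8%, isomer of the product from 6.44% to 38.6%, and side product from 18.7% to 31.6%.

A neighbour of beta charged with 0.060 M of solid substrate has a reckoned charge life by F of 32.8 h, so the reckoning keeps 8.33% of that charge at 30 h. That neighbour flask holds 2.3% of its charge then, solid or dissolved.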